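Hardest feature: the only stereocentre, C8, lies between the C7 aryl ketone (ring A, syringyl) and C9H2OH and carries the O4' aryloxy group of ring B. Once the ketone exists, C8 can epimerise, lose C9 by retro-aldol, or eliminate, so it is set while C7 is still a C=CH2 group.
Cuts: (a) O=C7 is exchanged for CH2=C7 (masked ketone). (b) C8–O4' is cut as η3-allyl-Pd plus phenol. (c) C1(ring A)–C7 and the C8–O bond of an oxirane are cut together as the arylative cyclisation of buta-2,3-dien-1-ol, which supplies C7, C8, C9 and the sacrificial CH2.
Forward: ring-A iodide + allenol → racemic 2-(1-arylvinyl)oxirane → union with the unprotected ring-B phenol (whole skeleton) → C=CH2 to C=O → desilylation. The target has no ring to build, and the oxirane is transient.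
Enabling feature: with O7 read as CH2, the triad C7(sp2, on ring A)–C8H(O4'–ring B)–C9H2OH is the 1,2-adduct of a phenol to a vinyl oxirane. The CH2 terminus of the allyl unit CH2–C7–C8 lets Pd change faces, so both epoxide enantiomers can converge.
Stereochemistry: C8 comes from the ligand-controlled dynamic kinetic asymmetric etherification (step 4) and is α to a carbonyl only in the last two, buffered, steps.

Key step: step 4

Remarks and assumptions
- Neolignan numbering is used: ring A = syringyl, C7 = carbonyl carbon, C8 = stereocentre, C9 = CH2OH, ring B = guaiacyl with O4'.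
- The target SMILES gives C8 = S (OAr > C7(=O) > C9 > H). In 8 the same spatial arrangement is called R, because C9H2OH outranks C7(=CH2)Ar. No bond at C8 changes after step 4.
- Assumption: the (S,S)-ligand is written for (R)-8 by analogy with the parent butadiene monoepoxide series. Ring A on the central allyl carbon may shift the syn/anti population, so the sense must be checked on the first run, and the (R,R)-ligand, equally available, is used if it proves opposite.
- Assumption: 1, 5 and 7 are catalogue compounds.

Step 1
Reactants: 1 4-bromo-2,6-dimethoxyphenol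
Product: 2 (4-bromo-2,6-dimethoxyphenoxy)triisopropylsilane
Conditions: TIPSCl, imidazole, DMF, rt
Reagents that add atoms: triisopropylsilyl chloride, CC(C)[Si](Cl)(C(C)C)C(C)C
Why: Standard silylation of a hindered phenol, which keeps the ring-A phenol from acting as a competing pronucleophile in steps 3 and 4 and from being oxidised by periodate in step 5.

Step 2
Reactants: 2 (4-bromo-2,6-dimethoxyphenoxy)triisopropylsilane
Product: 4 (4-iodo-2,6-dimethoxyphenoxy)triisopropylsilane, via aryllithium 3 (not isolated)
Conditions: n-BuLi, THF, −78 °C; then I2, −78 °C to rt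
Reagents that add atoms: iodine, II; n-butyllithium, [Li]CCCC (lithium stays only in intermediate 3)
Why: Halogen–lithium exchange followed by iodinolysis gives the iodide, whose oxidative addition should run at a temperature low enough for the vinyl oxirane of step 3 to survive.

Step 3
Reactants: 4 (4-iodo-2,6-dimethoxyphenoxy)triisopropylsilane; 5 buta-2,3-dien-1-ol
Product: 6 rac-2-{1-[3,5-dimethoxy-4-(triisopropylsilyloxy)phenyl]ethenyl}oxirane
Conditions: Pd(PPh3)4 (cat.), K2CO3, DMF, 60 °C
Reagents that add atoms: none
Why: In this Pd(0)-catalysed coupling–cyclisation of a 2,3-allenol with an aryl iodide, ArPdI carbopalladates the allene with ring A going to the central carbon (future C7), and the deprotonated hydroxyl closes the oxirane by 3-exo attack on the near terminus (C8) of the η3-allyl; the racemate is all that is needed.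

Step 4
Reactants: 6 rac-2-{1-[3,5-dimethoxy-4-(triisopropylsilyloxy)phenyl]ethenyl}oxirane; 7 dihydroconiferyl alcohol [4-(3-hydroxypropyl)-2-methoxyphenol]
Product: 8 (2R)-3-[3,5-dimethoxy-4-(triisopropylsilyloxy)phenyl]-2-[4-(3-hydroxypropyl)-2-methoxyphenoxy]but-3-en-1-ol
Conditions: [(η3-C3H5)PdCl]2 (cat.), (S,S)-DACH-naphthyl ligand {N,N'-[(1S,2S)-cyclohexane-1,2-diyl]bis[2-(diphenylphosphino)-1-naphthamide]} (cat.), CH2Cl2, rt, slow addition of 7
Reagents that add atoms: none
Why: Pd(0) opens both enantiomers of 6 with inversion to zwitterionic η3-allyl complexes spanning CH2–C7(ring A)–C8 with the C9 alkoxide attached, and these diastereomeric complexes should exchange the Pd-bound face by η3–η1–η3 slippage through the unsubstituted CH2 terminus faster than they are captured, helped by chloride from the precatalyst and by the slow addition of 7. The C9 alkoxide deprotonates O4'–H of 7 and the hydrogen-bonded phenoxide attacks the neighbouring terminus C8 anti to Pd, so the C8–O4' bond, the free C9–OH and the C7=CH2 group arise in one fully atom-economical event. The closest known reaction types are the Tsuji–Trost-type dynamic kinetic asymmetric additions of oxygen and nitrogen pronucleophiles to butadiene and isoprene monoepoxides, the branched-selective asymmetric etherification of vinylethylene carbonates with phenols, and the deracemising etherification of Morita–Baylis–Hillman carbonates with phenols, the last showing that centrally substituted allyl units fit the same ligand pocket. No ring is closed (the oxirane is opened), and the single new stereocentre C8 is controlled by the chiral pocket of the C2-symmetric diphosphine, which lets one of the equilibrating complexes react faster and should give (R)-8. The step needs attack at C8 rather than at CH2, secured by the alkoxide/phenoxide ion pair next to C8 and by the branched preference of this ligand class with phenols; it needs phenol over aliphatic OH, secured by the much higher acidity of O4'–H (aliphatic alcohols add only with a boron co-catalyst); and it needs no re-ionisation of 8, secured by the poor leaving-group ability of the electron-rich guaiacyl oxide at rt.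

Step 5
Reactants: 8 (2R)-3-[3,5-dimethoxy-4-(triisopropylsilyloxy)phenyl]-2-[4-(3-hydroxypropyl)-2-methoxyphenoxy]but-3-en-1-ol
Product: 10 (2S)-1-[3,5-dimethoxy-4-(triisopropylsilyloxy)phenyl]-3-hydroxy-2-[4-(3-hydroxypropyl)-2-methoxyphenoxy]propan-1-one, via vicinal diol 9 (not isolated)
Conditions: OsO4 (cat.), NaIO4, 2,6-lutidine, dioxane–H2O, 0 °C to rt
Reagents that add atoms: osmium tetroxide, O=[Os](=O)(=O)=O (oxygen carrier); sodium periodate, [Na+].[O-]I(=O)(=O)=O (terminal oxygen source)
Why: In this lutidine-buffered Lemieux–Johnson cleavage the electron-rich 1,1-disubstituted styrene is the only alkene and 9 holds the only vicinal diol, so only the sacrificial CH2 is lost, and C8 keeps its bonds and its configuration (R becomes S by CIP ranking only).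

Step 6
Reactants: 10 (2S)-1-[3,5-dimethoxy-4-(triisopropylsilyloxy)phenyl]-3-hydroxy-2-[4-(3-hydroxypropyl)-2-methoxyphenoxy]propan-1-one
Product: 11 (2S)-3-hydroxy-1-(4-hydroxy-3,5-dimethoxyphenyl)-2-[4-(3-hydroxypropyl)-2-methoxyphenoxy]propan-1-one (target)
Conditions: TBAF, AcOH (1:1), THF, 0 °C
Reagents that add atoms: none
Why: Fluoride cleaves the aryl silyl ether, which the para acyl group makes very labile, while the acetic acid buffer keeps the medium below the basicity needed for enolisation at C8, retro-aldol loss of C9 or β-elimination.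

Compound list
1 | 4-bromo-2,6-dimethoxyphenol | COc1cc(Br)cc(OC)c1O | starting material
2 | (4-bromo-2,6-dimethoxyphenoxy)triisopropylsilane | COc1cc(Br)cc(OC)c1O[Si](C(C)C)(C(C)C)C(C)C | intermediate
3 | [3,5-dimethoxy-4-(triisopropylsilyloxy)phenyl]lithium | [Li]c1cc(OC)c(O[Si](C(C)C)(C(C)C)C(C)C)c(OC)c1 | intermediate
4 | (4-iodo-2,6-dimethoxyphenoxy)triisopropylsilane | COc1cc(I)cc(OC)c1O[Si](C(C)C)(C(C)C)C(C)C | intermediate
5 | buta-2,3-dien-1-ol | C=C=CCO | starting material
6 | rac-2-{1-[3,5-dimethoxy-4-(triisopropylsilyloxy)phenyl]ethenyl}oxirane | C=C(C1CO1)c1cc(OC)c(O[Si](C(C)C)(C(C)C)C(C)C)c(OC)c1 | intermediate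
7 | dihydroconiferyl alcohol, 4-(3-hydroxypropyl)-2-methoxyphenol | COc1cc(CCCO)ccc1O | starting material
8 | (2R)-3-[3,5-dimethoxy-4-(triisopropylsilyloxy)phenyl]-2-[4-(3-hydroxypropyl)-2-methoxyphenoxy]but-3-en-1-ol | COc1cc(CCCO)ccc1O[C@@H](CO)C(=C)c1cc(OC)c(O[Si](C(C)C)(C(C)C)C(C)C)c(OC)c1 | intermediate
9 | (3S)-2-[3,5-dimethoxy-4-(triisopropylsilyloxy)phenyl]-3-[4-(3-hydroxypropyl)-2-methoxyphenoxy]butane-1,2,4-triol, both C2 epimers | COc1cc(CCCO)ccc1O[C@@H](CO)C(O)(CO)c1cc(OC)c(O[Si](C(C)C)(C(C)C)C(C)C)c(OC)c1 | intermediate
10 | (2S)-1-[3,5-dimethoxy-4-(triisopropylsilyloxy)phenyl]-3-hydroxy-2-[4-(3-hydroxypropyl)-2-methoxyphenoxy]propan-1-one | COc1cc(CCCO)ccc1O[C@@H](CO)C(=O)c1cc(OC)c(O[Si](C(C)C)(C(C)C)C(C)C)c(OC)c1 | intermediate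
11 | (2S)-3-hydroxy-1-(4-hydroxy-3,5-dimethoxyphenyl)-2-[4-(3-hydroxypropyl)-2-methoxyphenoxy]propan-1-one | COc1cc(CCCO)ccc1O[C@@H](CO)C(=O)c1cc(OC)c(O)c(OC)c1 | target

Total step count: 6. Longest linear sequence: 6 (1 → 2 → 4 → 6 → 8 → 10 → 11).

Steps most likely to fail

Step 4. The phenoxide may attack the CH2 terminus, capture may occur before face exchange is complete, or ring A on the central carbon may shift the syn/anti population of the allyl complex. Each of these would lower regio- or enantioselectivity. The fallback replaces the dynamic process by a classical resolution followed by an SN2 inversion.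
- It sets out from 6. Hydrolytic kinetic resolution uses the (salen)Co(III) acetate antipode matched to the (S)-epoxide and about half an equivalent of water.
- This should give (2S)-3-[3,5-dimethoxy-4-(triisopropylsilyloxy)phenyl]but-3-ene-1,2-diol F1. Water enters at the oxirane CH2 and C8 is untouched. The unreacted (R)-epoxide is separated.
- Selective acylation of the primary hydroxyl with pivaloyl chloride and pyridine gives (2S)-3-[3,5-dimethoxy-4-(triisopropylsilyloxy)phenyl]-2-hydroxybut-3-en-1-yl pivalate F2.
- Mitsunobu etherification (PPh3, DIAD) with commercial methyl 3-(4-hydroxy-3-methoxyphenyl)propanoate inverts C8 to the (R)-configured aryl ether diester F3.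
- LiAlH4 at 0 °C reduces the methyl ester to the side-chain alcohol and removes the pivalate in the same operation, which brings the sequence back to the route at 8.

Step 3. The unsubstituted primary allenol may close the three-membered ring sluggishly, the alkoxide may close on the CH2 terminus to a dihydrofuran, or Pd may isomerise the vinyl oxirane once formed. The fallback builds the oxirane from a carbonyl group and does not use the allene.
- It sets out from 2. Bromine–lithium exchange, triisopropyl borate and acidic work-up give [3,5-dimethoxy-4-(triisopropylsilyloxy)phenyl]boronic acid F4.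
- Suzuki–Miyaura coupling with commercial 2-bromoprop-2-en-1-ol gives 2-[3,5-dimethoxy-4-(triisopropylsilyloxy)phenyl]prop-2-en-1-ol F5.
- MnO2 oxidation gives 2-[3,5-dimethoxy-4-(triisopropylsilyloxy)phenyl]prop-2-enal F6.
- Corey–Chaykovsky epoxidation with dimethylsulfonium methylide adds 1,2 to the aldehyde and comes back to the route at 6.

Step 5. The oxidants may attack the two electron-rich rings, or configuration may erode slowly while the new ketone sits in the aqueous buffered medium. The fallback replaces the glycol pathway by a cycloaddition/cycloreversion in a cold, non-aqueous, base-free medium.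
- It sets out from 8. Ozonolysis in CH2Cl2 at −78 °C to an indicator end-point gives the secondary ozonide of 8 F7.
- The ozonide is reduced cold with PPh3, which returns to the route at 10.

Further compounds
F1 | step 4 | (2S)-3-[3,5-dimethoxy-4-(triisopropylsilyloxy)phenyl]but-3-ene-1,2-diol | O[C@H](CO)C(=C)c1cc(OC)c(O[Si](C(C)C)(C(C)C)C(C)C)c(OC)c1
F2 | step 4 | (2S)-3-[3,5-dimethoxy-4-(triisopropylsilyloxy)phenyl]-2-hydroxybut-3-en-1-yl pivalate | O[C@H](COC(=O)C(C)(C)C)C(=C)c1cc(OC)c(O[Si](C(C)C)(C(C)C)C(C)C)c(OC)c1
F3 | step 4 | methyl 3-[4-({(2R)-3-[3,5-dimethoxy-4-(triisopropylsilyloxy)phenyl]-1-(pivaloyloxy)but-3-en-2-yl}oxy)-3-methoxyphenyl]propanoate | COC(=O)CCc1ccc(O[C@@H](COC(=O)C(C)(C)C)C(=C)c2cc(OC)c(O[Si](C(C)C)(C(C)C)C(C)C)c(OC)c2)c(OC)c1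
F4 | step 3 | [3,5-dimethoxy-4-(triisopropylsilyloxy)phenyl]boronic acid | OB(O)c1cc(OC)c(O[Si](C(C)C)(C(C)C)C(C)C)c(OC)c1
F5 | step 3 | 2-[3,5-dimethoxy-4-(triisopropylsilyloxy)phenyl]prop-2-en-1-ol | C=C(CO)c1cc(OC)c(O[Si](C(C)C)(C(C)C)C(C)C)c(OC)c1
F6 | step 3 | 2-[3,5-dimethoxy-4-(triisopropylsilyloxy)phenyl]prop-2-enal | C=C(C=O)c1cc(OC)c(O[Si](C(C)C)(C(C)C)C(C)C)c(OC)c1
F7 | step 5 | secondary ozonide (1,2,4-trioxolane) of 8, both epimers at the ring carbon C7 | COc1cc(CCCO)ccc1O[C@@H](CO)C1(OCOO1)c1cc(OC)c(O[Si](C(C)C)(C(C)C)C(C)C)c(OC)c1
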